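How much of the electrophile has reacted in this flask at the asked time, and how much of the unused nucleophile is still free?

| flask | electrophile | nucleophile | free base | remark | time |
|---|---|---|---|---|---|
| north-west | 0.050 M (fed, over 12 min) | 0.090 M | 0.025 M | the very flask that is asked about, followed so far |  |
| south-east | 0.025 M (fed, over 12 min) | 0.090 M | 0.025 M | run made earlier |  |
| flask | 0.050 M (fed, over 12 min) | 0.0900 M | 0.0250 M |  | 80 min |

| run | time / min | electrophile / % | target / % |
|---|---|---|---|
| north-west | 2.50 | 16.0 | 1.8 |
| north-west | 6.00 | 28.0 | 5.1 |
| north-west | 15.0 | 30.2 | 23.7 |
| north-west | 30.0 | 18.3 | 34.7 |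
| south-east | 2.50 | 15.4 | 2.9 |
| south-east | 6.00 | 29.5 | 6.6 |
| south-east | 15.0 | 29.5 | 24.5 |
| south-east | 30.0 | 16.1 | 38.1 |

(standard deviation of a reading: 1 percentage point)
- part of the electrophile that has reacted at 80 min
- share of the unused nucleophile that is free and not bound as protonated nucleophile, at 80 min
- what has gone from electrophile into another species counts as reacted, even if it can come back
- percentages count the whole charge, also what has not yet gone in
- the earlier runs do not show how much of nucleophile is bound; that part of a forecast is a guess

1. I assume each electrophile turned to product uses one nucleophile and sets one acid free, and that the free base takes acid first. So w = 50.0% is the base cover, the free base charged over the electrophile charged.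

2. Let cA be the electrophile charged, cB the nucleophile charged, and m the share of cA made into product. I take acid beyond the cover, (m − w)·cA, to sit on nucleophile. The free share f is then the unused cB − m·cA, less that overflow, over the unused.

3. My first bracket for f runs from m = w, where f = 100%, down to m = 100%, where f = 37.5%.

4. I tighten it from the readings of this flask. At 15.0 min, the part that is neither electrophile nor target is 1.53 times the electrophile read. If that part stays parked in that ratio, then at 30.0 min I reckon m at 53.8%, above the cover. Since m can only grow later, I put f at 80 min below 97.0%.

5. Between those two readings the electrophile falls at 0.0334 min⁻¹. Held to 80 min, that pace gives m = 91.3% and f = 53.4%. I take that m as my ceiling, since by this reckoning less nucleophile is unused at 80 min than at 30.0 min. On the same reckoning I put the reacted part at 80 min between 81.7% and 96.6%.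

6. The forecast, 86% and 88% (“but this is a guess”), stands inside both brackets.

The flask gives 91.0% reacted and 77.0% free.

    electrophile + nucleophile → acid set free + target (k = 0.818 M⁻¹ min⁻¹)
    nucleophile + acid set free ⇌ protonated nucleophile, settled at all times (K = 10000 M⁻¹)
    acid set free + free base ⇌ salt of the base, settled at all times (K = 2.44 × 10⁶ M⁻¹)
    electrophile ⇌ dormant form (K = 1.68, k = 0.164 min⁻¹)
    target ⇌ isomer of the product (K = 1.04, k = 0.0268 min⁻¹)

At 80.0 min this flask holds 40.8% target and 33.0% isomer of the product, so m is 73.8%. The overflow past w is then 0.0119 M, and protonated nucleophile stands at 0.0122 M. In a neighbour flask with 0.12 M of electrophile, w falls to 20.8% and m is 46.6%. The overflow there is 0.0310 M, protonated nucleophile stands at 0.0302 M, and 11.3% of the unused nucleophile is free.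

(The data stem from a simulated flask on assumed constants, and the scatter is random.)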